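**Analysis of the target**

The target 15 is a 2H-chromene: a benzene ring fused to a pyran ring made up of O1, the quaternary C2, the C3=C4 double bond (conjugated with the arene), C4a and C8a. The benzene ring carries an acetyl group at C6 (para to O1) and a methoxy group at C8 (ortho to O1). C2 bears a methyl group and a CH2O unit esterified with (E)-ferulic acid, so the molecule is a chromene alcohol and a phenolic cinnamic acid joined by one ester bond. The only stereocentre is C2, of (R) configuration. It is a fully substituted tertiary ether carbon whose two exocyclic groups differ only as CH3 and CH2O-acyl, and there is no second stereocentre to relay or correct it. Sensitive groups are the 2H-chromene (electrocyclic ring opening under UV light or strong heating would erase C2), the ester, the free phenol with its (E)-cinnamate, and the enolisable methyl ketone. The difficulty is to set this tertiary ether centre enantioselectively on an arene whose oxygen is deactivated by the para acetyl group. The strategy rests on one mapping: O1–C8a–C4a–C4 is the heterodiene of an ortho-quinone methide (acetovanillone plus one carbon), and C3–C2 with its methyl and CH2OH groups is the skeleton of 2-methylprop-2-en-1-ol (4), with matching polarity (nucleophilic CH2 to C4, cation-stabilising disubstituted carbon to O1).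

**Retrosynthetic reasoning**

15 from 14. The last operation is removal of a silyl ether from the ferulate phenol. Keeping the phenol masked until the end prevents it from competing as an acyl acceptor, and the unmasking is mild enough for the ester and the chromene.

14 from 10 and 13. The acyl C–O bond of the ester is cut. This is the one convergent cut in the molecule and it separates the stereochemical problem (10) from the electron-rich cinnamoyl unit, which would not survive the installation of C3=C4. Acid 13 comes from ferulic acid 11 through the doubly silylated 12. The forward reaction has to acylate a primary, neopentyl-type hydroxyl at oxygen.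

10 from 9, 8 and 7. The C3=C4 double bond is removed, leading back to the saturated chroman with its alcohol as acetate 7. The saturated pyran is exactly what a [4+2] between a heterodiene and a simple alkene delivers, and the chroman centre has no electrocyclic racemisation pathway. In the forward direction C4 is the only benzylic CH2 and C2 is quaternary, so benzylic bromination (8) and dehydrobromination can only give the C3=C4 alkene (9). The acetate keeps the hydroxyl from trapping the C4 electrophile as a bridged ether.

7 from 6. Simple acetylation of the primary alcohol.

6 from 5 and 4, and 5 from 3. Two ring bonds, C3–C4 and O1–C2, are cut together in a retro-[4+2]. This reveals ortho-quinone methide 5 and alkene 4, and 5 is the dehydration product of salicyl alcohol 3. Cutting here removes the ring, both skeletal bonds and the stereocentre in one operation and leaves achiral partners that are commercial or one step away. The forward reaction must generate 5 catalytically, direct the CH2 terminus of 4 to the methide carbon and select one face of the disubstituted alkene carbon for bonding to O1.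

3 from 1 and 2. The C4–C4a bond is cut ortho to the phenol, giving acetovanillone 1 and formaldehyde 2. Only one ortho position of 1 is free and the para position is blocked, so regiochemistry is fixed by the substrate.

**Alternatives that were turned down**

Alternative 1: The side-chain CH2–O bond is traced back to a C–H bond of one of two enantiotopic methyl groups in 2-(4-acetyl-2-bromo-6-methoxyphenoxy)-2-methylpropanoic acid A1.
- Key step: Pd(OAc)2 (divalent palladium), a chiral mono-protected amino-acid-type ligand and a hydroperoxide oxidant would cleave one methyl C–H of A1 under carboxylate direction and close the CH2–O bond, giving the β-lactone (3S)-3-(4-acetyl-2-bromo-6-methoxyphenoxy)-3-methyloxetan-2-one A2.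
- For: A1 is about two steps from 1. The stereocentre arises by desymmetrising two identical groups under a covalently bound directing group, a more tightly organised event than the non-covalent recognition used in the chosen route. On that point this alternative is the stronger one.
- Against: the pyran ring is not formed in A2. The lactone carbonyl of A2 must be reduced in the presence of the methyl ketone, extended by one carbon and joined to the brominated ring carbon, and closure of an aryl bromide onto such an allylic ether prefers the five-membered exo mode. The α-aryloxy group slows carboxylate-directed C–H cleavage, the strained lactone is fragile, and the aryl bromide can be consumed by any zerovalent palladium formed.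
- Comparison: roughly thirteen steps against eight. The chosen route offers ring, both bonds and stereocentre in one step from a one-step precursor.

Alternative 2: Only O1–C2 is cut, with the carbon skeleton pre-assembled as (2E)-4-(5-acetyl-2-hydroxy-3-methoxyphenyl)-2-methylbut-2-en-1-yl acetate A3.
- Key step: a chiral selenophosphoramide Lewis base would transfer a phenylsulfenyl cation from an N-sulfenyl imide to the alkene of A3, and the phenol oxygen would open the thiiranium ion at the tertiary carbon anti to sulfur. The product is (2S,3R)-2-(acetoxymethyl)-6-acetyl-8-methoxy-2-methyl-3-(phenylthio)chroman A4, and sulfoxide elimination from A4 would later give C3=C4.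
- For: enantioselective sulfenofunctionalisation with phenol nucleophiles is an existing reaction class, so the asymmetric step is better precedented than the chosen key step. The sulfur at C3 of A4 is also a cleaner handle for the double bond than radical bromination.
- Against: A3 needs four to five steps to place an (E)-trisubstituted allylic acetate ortho to the phenol, and its E/Z purity caps the enantiomeric purity at C2. The para-acetyl phenol is a weak nucleophile, the acetate carbonyl can compete for the thiiranium ion, and the CH2OAc group weakens the Markovnikov bias towards six-membered closure.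
- Comparison: about eleven to twelve linear steps. The chosen route trades precedent for brevity and for partners that need no alkene-geometry control.

Alternative 3: C4 is excised (C3–C4 and C4–C4a), leading to (2S)-5-bromo-2-{[tert-butyl(dimethyl)silyl]oxymethyl}-7-methoxy-2-methyl-1-benzofuran-3(2H)-one A5.
- Key step: a silylated diazomethane activated by BF3·OEt2 would add to the C3 ketone of A5 and the aryl carbon would shift with loss of nitrogen. This gives (2S)-6-bromo-2-{[tert-butyl(dimethyl)silyl]oxymethyl}-8-methoxy-2-methylchroman-3-one A6, and the ketone of A6 would then be reduced and the alcohol dehydrated to C3=C4.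
- For: the quaternary centre of A5 would be set by enolate chemistry of a benzofuranone, a well-precedented asymmetric manifold, and cannot epimerise during the expansion. The C3 ketone of A6 gives regiodefined access to the alkene. On reliability of stereocentre formation this alternative is stronger.
- Against: aryl versus alkyl migration is not guaranteed, and the wrong shift gives a chroman-4-one. Homologation next to a quaternary carbon is sluggish and can over-insert. The acetyl group must be carried as bromide throughout, adding a late acylation step.
- Comparison: thirteen to fourteen linear steps with no convergence. The chosen route carries the native acetyl group from the first step.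

Key step: step 2

Assumption: the sense of induction of the new cycloaddition cannot be derived reliably in advance; both catalyst antipodes are equally accessible, and the one delivering (2R)-6 would be used.

**Route**

Step 1
Reactants: 1 acetovanillone; 2 formaldehyde
Product: 3 salicyl alcohol 1-[4-hydroxy-3-(hydroxymethyl)-5-methoxyphenyl]ethanone
Conditions: 37% aq. CH2O (3 equiv), NaOH (1.1 equiv), H2O, rt → 45 °C; then aq. HCl to pH 5
Reagents that add atoms: none
Why: Lederer–Manasse hydroxymethylation; the phenoxide of 1 attacks formaldehyde through its only free ortho carbon, the para position being blocked by acetyl and the other ortho position by methoxy, so one regioisomer forms and a second hydroxymethylation is impossible. The para-acyl phenoxide is a vinylogous carboxylate and enolises poorly at the methyl ketone, which restrains aldol hydroxymethylation there.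

Step 2
Reactants: 3 salicyl alcohol 1-[4-hydroxy-3-(hydroxymethyl)-5-methoxyphenyl]ethanone; 4 2-methylprop-2-en-1-ol
Product: 6 (2R)-6-acetyl-2-(hydroxymethyl)-8-methoxy-2-methylchroman, via ortho-quinone methide 5 (not isolated)
Conditions: chiral imidodiphosphorimidate acid [(Ar2BINOL)P(=NTf)]2NH (Ar2BINOL = 3,3'-bis[3,5-bis(trifluoromethyl)phenyl]-1,1'-binaphthalene-2,2'-diolate, Tf = SO2CF3; 5 mol %, the enantiomer that gives (2R)-6), 4 (5 equiv), 5 Å molecular sieves, CHCl3, −20 °C → rt
Reagents that add atoms: none
Why: Proposed new method: the strongly acidic, confined imidodiphosphorimidate protonates the benzylic hydroxyl of 3 and water leaves to give ortho-quinone methide 5, held as its O-protonated form in a hydrogen-bonded ion pair with the chiral anion; the closest known reaction type is the chiral Brønsted acid-catalysed inverse-demand hetero-Diels–Alder reaction of in situ ortho-quinone methides with styrenes and enol ethers, extended here to an unsubstituted methide and to a 1,1-dialkyl alkene with a free hydroxyl. The CH2 terminus of 4 attacks the methide carbon (C3–C4) and the charge developing on the disubstituted carbon is captured by the quinone methide oxygen (O1–C2) in a concerted but asynchronous [4+2] event. The pyran ring is thus closed by intermolecular cycloaddition, the O1–C2 bond being the later, ring-closing one, and the arene is restored. Regiochemistry follows from polarity, since only attack through CH2 places charge on a tertiary carbon. The new stereocentre C2 is under catalyst control: the allylic OH of 4 donates a hydrogen bond to a sulfonyl or phosphoryl oxygen of the anion while the O1–H of protonated 5 is bound to the same anion, so that CH2OH and CH3 occupy different sites in the pocket and one face of the alkene carbon meets O1. The step needs C- over O-attack by 4 and enantioface selection; benzyl ether formation by alcohols is reversible under the acid and returns through 5, whereas the cycloaddition is irreversible. The acetyl and methoxy groups block the para and second ortho positions of 3 and so prevent Friedel–Crafts self-condensation, and excess 4 with sieves keeps 5 dilute and limits its dimerisation.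

Step 3
Reactants: 6 (2R)-6-acetyl-2-(hydroxymethyl)-8-methoxy-2-methylchroman
Product: 7 (2R)-2-(acetoxymethyl)-6-acetyl-8-methoxy-2-methylchroman
Conditions: Ac2O (1.5 equiv), pyridine, 4-(dimethylamino)pyridine (5 mol %), CH2Cl2, 0 °C → rt
Reagents that add atoms: acetic anhydride, CC(=O)OC(C)=O
Why: Nucleophile-catalysed O-acylation of the only hydroxyl group. The acetate is inert to bromine radicals and keeps the oxygen from closing onto C4 as a bridged bicyclic ether in the next step.

Step 4
Reactants: 7 (2R)-2-(acetoxymethyl)-6-acetyl-8-methoxy-2-methylchroman
Product: 9 (2R)-2-(acetoxymethyl)-6-acetyl-8-methoxy-2-methyl-2H-chromene, via 4-bromochroman acetate 8 (not isolated)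
Conditions: N-bromosuccinimide (1.05 equiv), azobisisobutyronitrile (5 mol %), PhCF3, 80 °C; then DBU (2.0 equiv), rt → 50 °C, exclusion of light after base addition
Reagents that add atoms: none
Why: Wohl–Ziegler bromination selects C4–H, the only benzylic C–H bonds of 7 (benzylic bromination next to an aryl methyl ketone is standard), and E2 dehydrobromination of 8 can only use the C3 hydrogens because C2 is quaternary. The C3=C4 bond forms in conjugation with the arene and the C2 configuration is not touched.

Step 5
Reactants: 9 (2R)-2-(acetoxymethyl)-6-acetyl-8-methoxy-2-methyl-2H-chromene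
Product: 10 (2R)-6-acetyl-2-(hydroxymethyl)-8-methoxy-2-methyl-2H-chromene
Conditions: K2CO3 (0.2 equiv), MeOH, 0 °C → rt
Reagents that add atoms: none
Why: Base-catalysed transesterification of a primary acetate with methanol; the aryl ketone, aryl ethers and chromene double bond are inert to these conditions.

Step 6
Reactants: 11 (E)-ferulic acid
Product: 13 (E)-3-[4-(tert-butyldimethylsilyloxy)-3-methoxyphenyl]prop-2-enoic acid, via bis-silyl ferulate 12 (not isolated)
Conditions: TBSCl (2.3 equiv), imidazole (5 equiv), DMF, rt; then THF/H2O/AcOH (8:2:1), rt, 1 h
Reagents that add atoms: tert-butyldimethylsilyl chloride, CC(C)(C)[Si](C)(C)Cl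
Why: Imidazole-mediated silylation gives the silyl ether–silyl ester 12. The silyl ester is far more labile than the aryl silyl ether and is hydrolysed selectively by mild aqueous acid; base is avoided because it would cleave the aryl silyl ether.

Step 7
Reactants: 10 (2R)-6-acetyl-2-(hydroxymethyl)-8-methoxy-2-methyl-2H-chromene; 13 (E)-3-[4-(tert-butyldimethylsilyloxy)-3-methoxyphenyl]prop-2-enoic acid
Product: 14 [(2R)-6-acetyl-8-methoxy-2-methyl-2H-chromen-2-yl]methyl (E)-3-[4-(tert-butyldimethylsilyloxy)-3-methoxyphenyl]prop-2-enoate
Conditions: DCC (1.2 equiv), 4-(dimethylamino)pyridine (0.2 equiv), CH2Cl2, 0 °C → rt, subdued light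
Reagents that add atoms: none
Why: Steglich esterification; the acylpyridinium derived from 13 acylates the primary hydroxyl of 10 at oxygen, so the adjacent quaternary carbon only slows the reaction and C2 is not involved. The silyl ether prevents self-acylation of the phenol and the (E)-alkene geometry is carried through.

Step 8
Reactants: 14 [(2R)-6-acetyl-8-methoxy-2-methyl-2H-chromen-2-yl]methyl (E)-3-[4-(tert-butyldimethylsilyloxy)-3-methoxyphenyl]prop-2-enoate
Product: 15 [(2R)-6-acetyl-8-methoxy-2-methyl-2H-chromen-2-yl]methyl (E)-3-(4-hydroxy-3-methoxyphenyl)prop-2-enoate
Conditions: Bu4NF (1.1 equiv), AcOH (1.2 equiv), THF, 0 °C, subdued light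
Reagents that add atoms: none
Why: Fluoride-induced cleavage of the aryl silyl ether. Acetic acid protonates the phenoxide as it forms, so the cinnamate ester is not attacked and the methyl ketone is not enolised.

**Compound list**

1 | acetovanillone, 1-(4-hydroxy-3-methoxyphenyl)ethanone | CC(=O)c1ccc(O)c(OC)c1 | starting material
2 | formaldehyde (37% aqueous solution) | C=O | starting material
3 | 1-[4-hydroxy-3-(hydroxymethyl)-5-methoxyphenyl]ethanone | CC(=O)c1cc(CO)c(O)c(OC)c1 | intermediate
4 | 2-methylprop-2-en-1-ol (methallyl alcohol) | C=C(C)CO | starting material
5 | 4-acetyl-2-methoxy-6-methylidenecyclohexa-2,4-dien-1-one (ortho-quinone methide) | C=C1C=C(C(C)=O)C=C(OC)C1=O | intermediate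
6 | 1-[(2R)-2-(hydroxymethyl)-8-methoxy-2-methyl-3,4-dihydro-2H-chromen-6-yl]ethanone | OC[C@@]1(C)CCc2cc(C(C)=O)cc(OC)c2O1 | intermediate
7 | [(2R)-6-acetyl-8-methoxy-2-methyl-3,4-dihydro-2H-chromen-2-yl]methyl acetate | CC(=O)OC[C@@]1(C)CCc2cc(C(C)=O)cc(OC)c2O1 | intermediate
8 | [(2R)-6-acetyl-4-bromo-8-methoxy-2-methyl-3,4-dihydro-2H-chromen-2-yl]methyl acetate (both C4 epimers) | CC(=O)OC[C@@]1(C)CC(Br)c2cc(C(C)=O)cc(OC)c2O1 | intermediate
9 | [(2R)-6-acetyl-8-methoxy-2-methyl-2H-chromen-2-yl]methyl acetate | CC(=O)OC[C@@]1(C)C=Cc2cc(C(C)=O)cc(OC)c2O1 | intermediate
10 | 1-[(2R)-2-(hydroxymethyl)-8-methoxy-2-methyl-2H-chromen-6-yl]ethanone | OC[C@@]1(C)C=Cc2cc(C(C)=O)cc(OC)c2O1 | intermediate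
11 | (E)-ferulic acid, (E)-3-(4-hydroxy-3-methoxyphenyl)prop-2-enoic acid | COc1cc(/C=C/C(=O)O)ccc1O | starting material
12 | tert-butyldimethylsilyl (E)-3-[4-(tert-butyldimethylsilyloxy)-3-methoxyphenyl]prop-2-enoate | COc1cc(/C=C/C(=O)O[Si](C)(C)C(C)(C)C)ccc1O[Si](C)(C)C(C)(C)C | intermediate
13 | (E)-3-[4-(tert-butyldimethylsilyloxy)-3-methoxyphenyl]prop-2-enoic acid | COc1cc(/C=C/C(=O)O)ccc1O[Si](C)(C)C(C)(C)C | intermediate
14 | [(2R)-6-acetyl-8-methoxy-2-methyl-2H-chromen-2-yl]methyl (E)-3-[4-(tert-butyldimethylsilyloxy)-3-methoxyphenyl]prop-2-enoate | COc1cc(/C=C/C(=O)OC[C@@]2(C)C=Cc3cc(C(C)=O)cc(OC)c3O2)ccc1O[Si](C)(C)C(C)(C)C | intermediate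
15 | [(2R)-6-acetyl-8-methoxy-2-methyl-2H-chromen-2-yl]methyl (E)-3-(4-hydroxy-3-methoxyphenyl)prop-2-enoate | COc1cc(/C=C/C(=O)OC[C@@]2(C)C=Cc3cc(C(C)=O)cc(OC)c3O2)ccc1O | target

**Step count and least certain steps**

Total: 8 steps. Longest linear sequence: 7 steps (1, 2, 3, 4, 5, 7, 8); step 6 is a one-step side branch.

Step 2 (key step, proposed new method). Three things are most likely to go wrong.
- Face discrimination between CH3 and CH2OH may be weak, because two hydrogen bonds to one anion may not hold the small alkene rigidly.
- The quinone methide may drain into benzyl ethers and oligomers before the moderately nucleophilic alkene forms the C–C bond.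
- A stepwise pathway may intervene, in which the β-hydroxy cation undergoes a 1,2-hydride shift to an aldehyde instead of closing on O1.

The fallback uses known chemistry and starts from 3 and 4. Thermal dehydration of 3 in excess 4 (sealed tube, about 170 °C, no catalyst) generates 5, and its uncatalysed hetero-Diels–Alder reaction gives racemic 6-acetyl-2-(hydroxymethyl)-8-methoxy-2-methylchroman F1. Esterification of F1 with (S)-2-methoxy-2-phenylacetic acid (DCC, 4-(dimethylamino)pyridine) gives two diastereomers, separated by crystallisation or chromatography: the (2R)-chromanylmethyl (2S)-2-methoxy-2-phenylacetate F2 and its (2S)-chromanylmethyl diastereomer F3. Methanolysis of F2 (K2CO3, MeOH) returns to the route at 6.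

Step 1. Conversion may stall, the product may condense with a second phenoxide to a diarylmethane, and some hydroxymethylation may occur next to the ketone. The fallback starts from 1: Blanc chloromethylation (paraformaldehyde, concentrated HCl) gives 1-[3-(chloromethyl)-4-hydroxy-5-methoxyphenyl]ethanone F4, and hydrolysis of F4 with NaHCO3 in aqueous acetone returns to the route at 3.

Step 4. Premature loss of HBr during bromination would expose the new alkene to bromine (over-bromination at C3/C4), and the ionic pathway could brominate the ring or the acetyl group. The fallback starts from 7 and replaces the radical bromination–elimination with hydride-abstraction dehydrogenation by 2,3-dichloro-5,6-dicyano-1,4-benzoquinone in refluxing 1,4-dioxane, coming back at 9. It makes no new compound and is entered as F0.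

Step 7. Acylation of the neopentyl-type hydroxyl may be slow enough for the activated acid to rearrange to an unreactive N-acylurea. The fallback starts from 10 and builds the cinnamate on the alcohol instead. Heating 10 with Meldrum's acid in toluene gives the malonic half-ester 3-{[(2R)-6-acetyl-8-methoxy-2-methyl-2H-chromen-2-yl]methoxy}-3-oxopropanoic acid F5. Knoevenagel–Doebner condensation of F5 with vanillin (pyridine, catalytic piperidine) with decarboxylation gives the (E)-ferulate directly, returning at 15 and bypassing steps 6 and 8.

**Further compounds**

F1 | step 2 | racemic 1-[2-(hydroxymethyl)-8-methoxy-2-methyl-3,4-dihydro-2H-chromen-6-yl]ethanone | OCC1(C)CCc2cc(C(C)=O)cc(OC)c2O1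
F2 | step 2 | [(2R)-6-acetyl-8-methoxy-2-methyl-3,4-dihydro-2H-chromen-2-yl]methyl (2S)-2-methoxy-2-phenylacetate | CO[C@H](C(=O)OC[C@@]1(C)CCc2cc(C(C)=O)cc(OC)c2O1)c1ccccc1
F3 | step 2 | [(2S)-6-acetyl-8-methoxy-2-methyl-3,4-dihydro-2H-chromen-2-yl]methyl (2S)-2-methoxy-2-phenylacetate | CO[C@H](C(=O)OC[C@]1(C)CCc2cc(C(C)=O)cc(OC)c2O1)c1ccccc1
F4 | step 1 | 1-[3-(chloromethyl)-4-hydroxy-5-methoxyphenyl]ethanone | CC(=O)c1cc(CCl)c(O)c(OC)c1
F0 | step 4 | none | none
F5 | step 7 | 3-{[(2R)-6-acetyl-8-methoxy-2-methyl-2H-chromen-2-yl]methoxy}-3-oxopropanoic acid | O=C(O)CC(=O)OC[C@@]1(C)C=Cc2cc(C(C)=O)cc(OC)c2O1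
A1 | alternative 1 | 2-(4-acetyl-2-bromo-6-methoxyphenoxy)-2-methylpropanoic acid | CC(C)(Oc1c(Br)cc(C(C)=O)cc1OC)C(=O)O
A2 | alternative 1 | (3S)-3-(4-acetyl-2-bromo-6-methoxyphenoxy)-3-methyloxetan-2-one | O=C1OC[C@]1(C)Oc1c(Br)cc(C(C)=O)cc1OC
A3 | alternative 2 | (2E)-4-(5-acetyl-2-hydroxy-3-methoxyphenyl)-2-methylbut-2-en-1-yl acetate | CC(=O)OC/C(C)=C/Cc1cc(C(C)=O)cc(OC)c1O
A4 | alternative 2 | (2S,3R)-2-(acetoxymethyl)-6-acetyl-8-methoxy-2-methyl-3-(phenylthio)chroman | CC(=O)OC[C@@]1(C)[C@H](Sc2ccccc2)Cc2cc(C(C)=O)cc(OC)c2O1
A5 | alternative 3 | (2S)-5-bromo-2-{[tert-butyl(dimethyl)silyl]oxymethyl}-7-methoxy-2-methyl-1-benzofuran-3(2H)-one | CC(C)(C)[Si](C)(C)OC[C@@]1(C)C(=O)c2cc(Br)cc(OC)c2O1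
A6 | alternative 3 | (2S)-6-bromo-2-{[tert-butyl(dimethyl)silyl]oxymethyl}-8-methoxy-2-methylchroman-3-one | CC(C)(C)[Si](C)(C)OC[C@@]1(C)C(=O)Cc2cc(Br)cc(OC)c2O1
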